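all flasks: starting material 14 mM; coupling partner 16.8 mM
- gamma: protic impurity 0.39 mM; run made earlier
- beta: protic impurity 0.62 mM; run made earlier
- flask: protic impurity 0.280 mM; time 1.5 h

| run | time / min | side product / % | target / % | starting material / % | intermediate / % |
|---|---|---|---|---|---|
| gamma | 6.00 | 27 | 22 | 37 | 9 |
| gamma | 20.0 | 50 | 31 | 14 | 5 |
| gamma | 30.0 | 54 | 33 | 9 | 5 |
| gamma | 50.0 | 63 | 32 | 1 | 5 |
| gamma | 80.0 | 63 | 31 | 0 | 6 |
| beta | 6.00 | 25 | 26 | 35 | 5 |
| beta | 10.0 | 33 | 28 | 26 | 5 |
| beta | 20.0 | 51 | 33 | 15 | 3 |
| beta | 40.0 | 56 | 30 | 2 | 5 |
| beta | 80.0 | 62 | 30 | 2 | 4 |

(readings scatter by 1.5 percentage points)

- target is meant together with its crystals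
- solid, in amounts per volume of the solution: crystals
- on the list of suspects stand: starting material + coupling partner -> intermediate; starting material -> side product; coupling partner + intermediate -> target; crystals <-> target; coupling partner -> decomposed reagent; starting material + protic impurity -> quenched substrate

1. the largest share of what was charged as starting material, at 1.5 h belongs to (intermediate / target / side product / starting material)
2. the largest share itself, whichever of these holds it, in percent of the starting material charged

- In the first minutes both routes run: at 6.00 min the gamma run holds 27% side product against 31.0% target plus intermediate, a ratio of 0.871.
- From 20.0 min to 80.0 min target plus intermediate reads 36.0% to 37.0%, while starting material falls from 14% to 0% and side product climbs to 63%, so this late stretch is the one to watch.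
- The last gamma reading gives 1.70 for side product over target plus intermediate, the end split, a yield ratio read at these charges and no constant of the competition, or 0.231 in logarithms; the beta run, with more protic impurity, reads 0.261.
- We take 2.00% of the charge as lost to the protic impurity and bound the flask by two extremes: with the early ratio kept to the end, side product stands at 45.6%; with no coupling at all, at 98.0%.
- The gamma ratio rises from 0.871 to 1.70 along the run, away from the first extreme and towards the second, so we place the flask between them, and our split puts side product at 61.7%.
- The forecast says side product at 63%, slightly above our figure, and holds that “the two runs show no clear trend with impurity within the noise”.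
- The flask gives side product at 62.3% after 1.5 h, with target at 31.2% and intermediate at 4.47%, so its split is 1.75 against the 1.70 read from the gamma run.

    starting material + coupling partner → intermediate (k = 0.180 /M/s)
    starting material → side product (k = 0.00120 /s)
    coupling partner + intermediate → target (k = 1.50 /M/s)
    crystals ⇌ target, rate k4*(cs4 - [target]) while solid is left; crystals form when [target] > cs4 (solubility = 2.60 mM, k = 0.170 /s)
    coupling partner → decomposed reagent (k = 0.00230 /s)
    starting material + protic impurity → quenched substrate (k = 11.0 /M/s)

- The forecast's choice of side product stops holding once the coupling partner is raised by a factor of 1.56, to 26.1 mM, where side product and target hold the same. The neighbouring flask goes further, with 67 mM of coupling partner: its split is 0.186, or −0.730 in logarithms, which is 0.961 below 0.231 and ten times lower than the gamma split. That flask holds most as target, at 82.5% against 15.4% side product.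

(The data come from a simulation with constants of no real substance; the scatter is artificial.)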